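**Strategy.** The C40 chain is cut at C15=C15' (Wittig) into a ring E phosphonium half from (R)-alpha-ionone and a ring A C20 aldehyde. Everything rests on making the trisubstituted C9=C10 alkene (carotenoid numbering), which bears methyl C19 and is conjugated to the C7≡C8 alkyne on ring A, as the pure 9E isomer. The key step does this in one operation: syn methylalumination of the terminal C9≡C10 alkyne of a ring A buta-1,3-diyne, then palladium/zinc coupling of the alkenylalane with an E,E-iododiene, forming C9–CH3 and C10–C11. The precursor is the (R)-silyloxy ring A diyne, C6–C7≡C8–C9≡C10–H.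

Key step: step 9

Assumption: (R)-alpha-ionone is bought enantiomerically pure; carotenoid numbering is used throughout, with primed locants for the ring E half (the 2,6,6-trimethylcyclohex-2-enyl end).

**Ring A diyne**

Step 1
Reactants: 1 ketoisophorone (2,6,6-trimethylcyclohex-2-ene-1,4-dione)
Product: 2 (6R)-levodione [(R)-2,2,6-trimethylcyclohexane-1,4-dione]
Conditions: ene-reductase OYE2 (old yellow enzyme), NADP+ (cat.), D-glucose, glucose dehydrogenase, KH2PO4/K2HPO4 buffer pH 7, 30 °C; prompt extraction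
Reagents that add atoms: none
Why: Ene-reductase trans-hydrogenation of the doubly activated ring C=C bond, a benchmark asymmetric bioreduction of this enedione; hydride and proton are delivered inside the chiral active site, so the methyl-bearing carbon should be formed as R.

Step 2
Reactants: 2 (6R)-levodione
Product: 3 (4R,6R)-actinol [(4R,6R)-4-hydroxy-2,2,6-trimethylcyclohexan-1-one]
Conditions: LiBH(s-Bu)3, THF, −78 °C; then H2O
Reagents that add atoms: none
Why: Diastereoselective ketone reduction by a bulky trialkylborohydride: the C1 carbonyl is screened by its three alpha substituents, and at C4 the axial C2 methyl blocks axial approach, so hydride should enter equatorially (as in 3,3,5-trimethylcyclohexanone) and give the alcohol trans to the C6 methyl, that is 4R under control of the C6 centre.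

Step 3
Reactants: 3 (4R,6R)-actinol
Product: 4 (4R,6R)-4-[(tert-butyldimethylsilyl)oxy]-2,2,6-trimethylcyclohexan-1-one
Conditions: TBSCl, imidazole, DMF, rt
Reagents that add atoms: tert-butyldimethylsilyl chloride, CC(C)(C)[Si](C)(C)Cl
Why: Standard imidazole-promoted silylation of the secondary alcohol, which protects it against the bases and organometallics of steps 4 to 9 without touching a stereocentre.

Step 4
Reactants: 4 silylated actinol
Product: 6 (R)-4-[(tert-butyldimethylsilyl)oxy]-2,6,6-trimethylcyclohex-1-en-1-yl trifluoromethanesulfonate (ring A enol triflate), via lithium enolate 5 (not isolated)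
Conditions: LiN(i-Pr)2, THF, −78 °C; then PhNTf2, −78 °C to rt
Reagents that add atoms: N-phenylbis(trifluoromethanesulfonimide), O=S(=O)(N(c1ccccc1)S(=O)(=O)C(F)(F)F)C(F)(F)F
Why: Enolate O-triflation: only C6 carries an alpha hydrogen, so LiN(i-Pr)2 gives a single enolate that PhNTf2 traps as the tetrasubstituted enol triflate; the C6 centre is erased on purpose and the silyloxy centre (C3 of the carotenoid) is not involved.

Step 5
Reactants: 6 ring A enol triflate; 7 1,4-bis(trimethylsilyl)buta-1,3-diyne
Product: 10 {4-[(R)-4-[(tert-butyldimethylsilyl)oxy]-2,6,6-trimethylcyclohex-1-en-1-yl]buta-1,3-diyn-1-yl}trimethylsilane, via lithium 4-(trimethylsilyl)butadiynide 8 (not isolated), via chloro[4-(trimethylsilyl)butadiynyl]zinc 9 (not isolated)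
Conditions: 7, MeLi·LiBr, Et2O/THF, −78 °C to rt; ZnCl2, 0 °C; then 6, Pd(PPh3)4 (5 mol %, zerovalent palladium), THF, rt to 50 °C
Reagents that add atoms: none
Why: Negishi alkynylation: MeLi·LiBr removes one silyl group of 7 as tetramethylsilane, ZnCl2 converts the lithium diynide to the diynylzinc, and Pd(PPh3)4 couples it with the alkenyl triflate, a known reaction of 1,3-diynylzinc reagents that needs no copper and so avoids oxidative diyne dimerisation.

Step 6
Reactants: 10 ring A silyl diyne
Product: 11 tert-butyl{[(R)-4-(buta-1,3-diyn-1-yl)-3,5,5-trimethylcyclohex-3-en-1-yl]oxy}dimethylsilane (ring A terminal diyne)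
Conditions: K2CO3 (cat.), MeOH/THF, 0 °C; used at once in step 9
Reagents that add atoms: none
Why: Base-catalysed methanolysis of the alkynyl C–Si bond frees the terminal diyne, while the secondary alkyl silyl ether is stable to K2CO3 in methanol.

**Iododiene**

Step 7
Reactants: 12 (E)-3-methylpent-2-en-4-yn-1-ol
Product: 13 tert-butyldimethyl{[(E)-3-methylpent-2-en-4-yn-1-yl]oxy}silane
Conditions: TBSCl, imidazole, CH2Cl2, 0 °C to rt
Reagents that add atoms: tert-butyldimethylsilyl chloride, CC(C)(C)[Si](C)(C)Cl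
Why: Standard silylation of the primary allylic alcohol, needed because a free hydroxyl would consume the hydride and alane reagents of steps 8 and 9.

Step 8
Reactants: 13 silylated enynol
Product: 15 tert-butyl{[(2E,4E)-5-iodo-3-methylpenta-2,4-dien-1-yl]oxy}dimethylsilane, via alkenylzirconocene chloride 14 (not isolated)
Conditions: Cp2Zr(H)Cl, THF, rt, dark; then I2, 0 °C
Reagents that add atoms: iodine, II
Why: Hydrozirconation adds Zr–H syn across the terminal alkyne with zirconium at the unhindered terminal carbon, and iodinolysis of the C–Zr bond occurs with retention, so the new alkene should be E and the existing E alkene is untouched.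

**Key step and ring A C20 aldehyde**

Step 9
Reactants: 11 ring A terminal diyne; 15 E,E-iododiene
Product: 18 bis-silyl ether of the ring A C20 alcohol (C1 to C15; all-E; 7,8-didehydro), via alkenyldimethylalane 16 (not isolated), via alkenylzinc chloride 17 (not isolated)
Conditions: 11, AlMe3 (2.5 equiv), Cp2ZrCl2 (25 mol %), CH2Cl2, 0 °C to rt; volatiles removed in vacuo; then 15, ZnCl2 (1 equiv), Pd(PPh3)4 (5 mol %, zerovalent palladium), THF, rt, dark
Reagents that add atoms: trimethylaluminium, C[Al](C)C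
Why: AlMe3 and Cp2ZrCl2 form a chloride-bridged, polarised methylzirconocene–alane that adds methyl and metal syn across the terminal C9≡C10 bond, methyl to the internal carbon C9 and metal (zirconium, then aluminium by exchange) to C10, giving alkenylalane 16. After removal of excess AlMe3 the alkenyl group passes through zinc (17) to the divalent alkenylpalladium iodide formed by oxidative addition of 15 to zerovalent palladium, and reductive elimination forms C10–C11 with retention at both sp2 carbons. The closest known reaction type is the zirconium-catalysed methylalumination of terminal alkynes, conjugated enynes and silylbutadiyne with one-pot palladium/zinc (Negishi) coupling, as used in polyene synthesis. No ring is closed and no stereocentre is formed, and the C3 silyl ether is inert to the reagents. The step needs site selectivity for the terminal over the internal alkyne, methyl delivery to C9 and syn addition: the C7≡C8 bond is disubstituted and screened by the C1 gem-dimethyl and C5 methyl groups of ring A, the metal prefers the unhindered terminal carbon, and the concerted four-centre addition fixes 9E without any equilibrating intermediate. The 11E and 13E bonds come unchanged from 15.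

Step 10
Reactants: 18 bis-silyl ether
Product: 19 (2E,4E,6E)-9-[(R)-4-hydroxy-2,6,6-trimethylcyclohex-1-en-1-yl]-3,7-dimethylnona-2,4,6-trien-8-yn-1-ol (ring A C20 diol)
Conditions: n-Bu4NF (3 equiv), THF, 0 °C to rt, dark
Reagents that add atoms: none
Why: Fluoride cleaves both Si–O bonds (formation of the strong Si–F bond) under essentially neutral conditions that should not disturb the tetraenyne or the C3 centre.

Step 11
Reactants: 19 ring A C20 diol
Product: 20 (2E,4E,6E)-9-[(R)-4-hydroxy-2,6,6-trimethylcyclohex-1-en-1-yl]-3,7-dimethylnona-2,4,6-trien-8-ynal (ring A C20 aldehyde)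
Conditions: activated MnO2 (excess), CH2Cl2, rt, dark
Reagents that add atoms: none
Why: Chemoselective allylic oxidation: MnO2 oxidises the primary allylic C15 alcohol to the conjugated aldehyde but not the non-allylic secondary ring alcohol, and no acid or cation that could isomerise C9=C10 is involved.

**Ring E half**

Step 12
Reactants: 21 (R)-alpha-ionone
Product: 22 (2E,4E)-3-methyl-5-[(R)-2,6,6-trimethylcyclohex-2-en-1-yl]penta-2,4-dienenitrile
Conditions: (EtO)2P(O)CH2CN (1.3 equiv), NaH (1.2 equiv), THF, 0 °C; then 21, 0 °C to rt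
Reagents that add atoms: diethyl cyanomethylphosphonate, N#CCP(=O)(OCC)OCC
Why: Horner–Wadsworth–Emmons olefination of the methyl ketone with the stabilised cyanomethylphosphonate anion, which is too weak a base to deprotonate C6', should give mainly the 9'E nitrile; the minor 9'Z isomer is removed by chromatography here or after step 13.

Step 13
Reactants: 22 ring E C15 nitrile
Product: 24 (2E,4E)-3-methyl-5-[(R)-2,6,6-trimethylcyclohex-2-en-1-yl]penta-2,4-dienal, via N-(diisobutylalumino)imine 23 (not isolated)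
Conditions: i-Bu2AlH, hexane/CH2Cl2, −78 °C; then wet silica gel or aq. potassium sodium tartrate, 0 °C
Reagents that add atoms: water, O
Why: Partial reduction of the nitrile: i-Bu2AlH adds once to give the N-aluminoimine, which is stable at low temperature and is hydrolysed to the aldehyde on work-up.

Step 14
Reactants: 24 ring E C15 aldehyde
Product: 25 ethyl (2E,4E,6E,8E)-3,7-dimethyl-9-[(R)-2,6,6-trimethylcyclohex-2-en-1-yl]nona-2,4,6,8-tetraenoate (ethyl (R)-alpha-retinoate)
Conditions: triethyl 3-methyl-4-phosphonocrotonate, NaH, THF, 0 °C; then 24, 0 °C to rt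
Reagents that add atoms: ethyl (E)-4-(diethoxyphosphoryl)-3-methylbut-2-enoate, CCOC(=O)/C=C(\C)CP(=O)(OCC)OCC
Why: Vinylogous Horner–Wadsworth–Emmons olefination: the gamma-carbanion of the C5 phosphonate adds to the aldehyde and eliminates diethyl phosphate to form C11'=C12' with E selectivity, the 13'E ester being the expected main product and any 13'Z isomer being removed by chromatography.

Step 15
Reactants: 25 ethyl (R)-alpha-retinoate
Product: 26 (2E,4E,6E,8E)-3,7-dimethyl-9-[(R)-2,6,6-trimethylcyclohex-2-en-1-yl]nona-2,4,6,8-tetraen-1-ol ((R)-alpha-retinol)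
Conditions: i-Bu2AlH (2.2 equiv), THF, −78 °C to 0 °C; aq. potassium sodium tartrate
Reagents that add atoms: none
Why: i-Bu2AlH reduces the conjugated ester by 1,2-addition to the primary allylic alcohol without touching the polyene.

Step 16
Reactants: 26 (R)-alpha-retinol
Product: 27 [(2E,4E,6E,8E)-3,7-dimethyl-9-[(R)-2,6,6-trimethylcyclohex-2-en-1-yl]nona-2,4,6,8-tetraen-1-yl]triphenylphosphonium bromide
Conditions: PPh3·HBr, MeOH, 0 °C to rt, dark
Reagents that add atoms: triphenylphosphine hydrobromide, Br.c1ccc(cc1)P(c1ccccc1)c1ccccc1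
Why: Phosphonium salt formation from an allylic alcohol with PPh3·HBr, as used for retinol and for ring E C15 alcohols: the delocalised pentaenyl cation is trapped by PPh3 at the unhindered terminus C15', and in this alkyne-free half any equilibration favours the all-E chain.

**Union**

Step 17
Reactants: 27 ring E C20 phosphonium bromide; 20 ring A C20 aldehyde
Product: 29 (3R,6'R)-7,8-didehydro-beta,epsilon-caroten-3-ol (all-E; the target), via pentaenyl phosphorus ylide 28 (not isolated)
Conditions: 27 (1.5 equiv), NaOMe, CH2Cl2/MeOH, 0 °C; then 20, 0 °C to rt, dark, argon; any 15Z isomer isomerised by brief warming (about 60 °C, dark) or removed by chromatography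
Reagents that add atoms: none
Why: Wittig olefination of the polyenal with the semi-stabilised pentaenyl ylide made by NaOMe forms C15=C15' and tolerates the free C3 hydroxyl; the unhindered central bond should form mainly E, its Z isomer has the lowest thermal barrier to the E form among carotenoid isomers, and the C3 and C6' centres and the 9E enyne are spectators.

**Compound list**

1 | ketoisophorone (2,6,6-trimethylcyclohex-2-ene-1,4-dione) | CC1=CC(=O)CC(C)(C)C1=O | starting material
2 | (6R)-levodione, (R)-2,2,6-trimethylcyclohexane-1,4-dione | C[C@@H]1CC(=O)CC(C)(C)C1=O | intermediate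
3 | (4R,6R)-actinol, (4R,6R)-4-hydroxy-2,2,6-trimethylcyclohexan-1-one | C[C@@H]1C[C@@H](O)CC(C)(C)C1=O | intermediate
4 | (4R,6R)-4-[(tert-butyldimethylsilyl)oxy]-2,2,6-trimethylcyclohexan-1-one | C[C@@H]1C[C@@H](O[Si](C)(C)C(C)(C)C)CC(C)(C)C1=O | intermediate
5 | lithium (R)-4-[(tert-butyldimethylsilyl)oxy]-2,6,6-trimethylcyclohex-1-en-1-olate (not isolated) | CC1=C([O-])C(C)(C)C[C@H](O[Si](C)(C)C(C)(C)C)C1.[Li+] | intermediate
6 | (R)-4-[(tert-butyldimethylsilyl)oxy]-2,6,6-trimethylcyclohex-1-en-1-yl trifluoromethanesulfonate | CC1=C(OS(=O)(=O)C(F)(F)F)C(C)(C)C[C@H](O[Si](C)(C)C(C)(C)C)C1 | intermediate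
7 | 1,4-bis(trimethylsilyl)buta-1,3-diyne | C[Si](C)(C)C#CC#C[Si](C)(C)C | starting material
8 | lithium 4-(trimethylsilyl)buta-1,3-diyn-1-ide (not isolated) | [Li+].[C-]#CC#C[Si](C)(C)C | intermediate
9 | chloro[4-(trimethylsilyl)buta-1,3-diyn-1-yl]zinc (not isolated) | Cl[Zn]C#CC#C[Si](C)(C)C | intermediate
10 | {4-[(R)-4-[(tert-butyldimethylsilyl)oxy]-2,6,6-trimethylcyclohex-1-en-1-yl]buta-1,3-diyn-1-yl}trimethylsilane | CC1=C(C#CC#C[Si](C)(C)C)C(C)(C)C[C@H](O[Si](C)(C)C(C)(C)C)C1 | intermediate
11 | tert-butyl{[(R)-4-(buta-1,3-diyn-1-yl)-3,5,5-trimethylcyclohex-3-en-1-yl]oxy}dimethylsilane | CC1=C(C#CC#C)C(C)(C)C[C@H](O[Si](C)(C)C(C)(C)C)C1 | intermediate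
12 | (E)-3-methylpent-2-en-4-yn-1-ol | C#C/C(C)=C/CO | starting material
13 | tert-butyldimethyl{[(E)-3-methylpent-2-en-4-yn-1-yl]oxy}silane | C#C/C(C)=C/CO[Si](C)(C)C(C)(C)C | intermediate
14 | chlorobis(cyclopentadienyl)[(1E,3E)-5-[(tert-butyldimethylsilyl)oxy]-3-methylpenta-1,3-dien-1-yl]zirconium (not isolated) | Cl[Zr](C1C=CC=C1)(C1C=CC=C1)/C=C/C(C)=C/CO[Si](C)(C)C(C)(C)C | intermediate
15 | tert-butyl{[(2E,4E)-5-iodo-3-methylpenta-2,4-dien-1-yl]oxy}dimethylsilane | I/C=C/C(C)=C/CO[Si](C)(C)C(C)(C)C | intermediate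
16 | {(E)-4-[(R)-4-[(tert-butyldimethylsilyl)oxy]-2,6,6-trimethylcyclohex-1-en-1-yl]-2-methylbut-1-en-3-yn-1-yl}dimethylalane (not isolated) | CC1=C(C#C/C(C)=C/[Al](C)C)C(C)(C)C[C@H](O[Si](C)(C)C(C)(C)C)C1 | intermediate
17 | chloro{(E)-4-[(R)-4-[(tert-butyldimethylsilyl)oxy]-2,6,6-trimethylcyclohex-1-en-1-yl]-2-methylbut-1-en-3-yn-1-yl}zinc (not isolated) | CC1=C(C#C/C(C)=C/[Zn]Cl)C(C)(C)C[C@H](O[Si](C)(C)C(C)(C)C)C1 | intermediate
18 | tert-butyl{[(2E,4E,6E)-9-[(R)-4-[(tert-butyldimethylsilyl)oxy]-2,6,6-trimethylcyclohex-1-en-1-yl]-3,7-dimethylnona-2,4,6-trien-8-yn-1-yl]oxy}dimethylsilane | CC1=C(C#C/C(C)=C/C=C/C(C)=C/CO[Si](C)(C)C(C)(C)C)C(C)(C)C[C@H](O[Si](C)(C)C(C)(C)C)C1 | intermediate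
19 | (2E,4E,6E)-9-[(R)-4-hydroxy-2,6,6-trimethylcyclohex-1-en-1-yl]-3,7-dimethylnona-2,4,6-trien-8-yn-1-ol | CC1=C(C#C/C(C)=C/C=C/C(C)=C/CO)C(C)(C)C[C@H](O)C1 | intermediate
20 | (2E,4E,6E)-9-[(R)-4-hydroxy-2,6,6-trimethylcyclohex-1-en-1-yl]-3,7-dimethylnona-2,4,6-trien-8-ynal | CC1=C(C#C/C(C)=C/C=C/C(C)=C/C=O)C(C)(C)C[C@H](O)C1 | intermediate
21 | (R)-alpha-ionone, (E)-4-[(R)-2,6,6-trimethylcyclohex-2-en-1-yl]but-3-en-2-one | CC1=CCCC(C)(C)[C@H]1/C=C/C(C)=O | starting material
22 | (2E,4E)-3-methyl-5-[(R)-2,6,6-trimethylcyclohex-2-en-1-yl]penta-2,4-dienenitrile | CC1=CCCC(C)(C)[C@H]1/C=C/C(C)=C/C#N | intermediate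
23 | N-(diisobutylalumino)imine of aldehyde 24 (not isolated) | CC1=CCCC(C)(C)[C@H]1/C=C/C(C)=C/C=N[Al](CC(C)C)CC(C)C | intermediate
24 | (2E,4E)-3-methyl-5-[(R)-2,6,6-trimethylcyclohex-2-en-1-yl]penta-2,4-dienal | CC1=CCCC(C)(C)[C@H]1/C=C/C(C)=C/C=O | intermediate
25 | ethyl (2E,4E,6E,8E)-3,7-dimethyl-9-[(R)-2,6,6-trimethylcyclohex-2-en-1-yl]nona-2,4,6,8-tetraenoate | CC1=CCCC(C)(C)[C@H]1/C=C/C(C)=C/C=C/C(C)=C/C(=O)OCC | intermediate
26 | (R)-alpha-retinol, (2E,4E,6E,8E)-3,7-dimethyl-9-[(R)-2,6,6-trimethylcyclohex-2-en-1-yl]nona-2,4,6,8-tetraen-1-ol | CC1=CCCC(C)(C)[C@H]1/C=C/C(C)=C/C=C/C(C)=C/CO | intermediate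
27 | [(2E,4E,6E,8E)-3,7-dimethyl-9-[(R)-2,6,6-trimethylcyclohex-2-en-1-yl]nona-2,4,6,8-tetraen-1-yl]triphenylphosphonium bromide | CC1=CCCC(C)(C)[C@H]1/C=C/C(C)=C/C=C/C(C)=C/C[P+](c1ccccc1)(c1ccccc1)c1ccccc1.[Br-] | intermediate
28 | ylide of 27, (R)-alpha-retinylidenetriphenylphosphorane (not isolated) | CC1=CCCC(C)(C)[C@H]1/C=C/C(C)=C/C=C/C(C)=C/C=P(c1ccccc1)(c1ccccc1)c1ccccc1 | intermediate
29 | (3R,6'R)-7,8-didehydro-beta,epsilon-caroten-3-ol, all-E | CC1=CCCC(C)(C)[C@H]1/C=C/C(C)=C/C=C/C(C)=C/C=C/C=C(C)/C=C/C=C(\C)C#CC1=C(C)C[C@@H](O)CC1(C)C | target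

**Totals**

Total step count: 17. Longest linear sequence: 10 steps (steps 1 to 6, 9, 10, 11 and 17).

**Steps most likely to fail, with fallbacks**

Step 9. The acidic terminal C–H of the conjugated diyne may be metalated by AlMe3 instead of carbometalated, the diyne may oligomerise, or residual methyl-metal may transfer methyl to palladium in place of the alkenyl group. The fallback gives up carbometalation and takes the 9E bond ready-made from the commercial enynol. It sets out from enol triflate 6 and enynol 12. Sonogashira coupling (Pd(PPh3)4, copper iodide CuI, i-Pr2NH, THF) should give (E)-5-[(R)-4-[(tert-butyldimethylsilyl)oxy]-2,6,6-trimethylcyclohex-1-en-1-yl]-3-methylpent-2-en-4-yn-1-ol F1. MnO2 oxidation then gives the enynal F2. Horner–Wadsworth–Emmons extension with the C5 phosphonate of step 14 (NaH, THF) gives the C20 ethyl ester F3, and i-Bu2AlH reduction gives the mono-silylated C20 alcohol F4. n-Bu4NF cleaves the ring silyl ether, and the route is rejoined at diol 19.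

Step 17. The Wittig reaction may give poor E/Z control at C15=C15', and warming to correct it may let the 9E enyne drift. The fallback replaces the ylide by a phosphonate carbanion, which is E-selective with enals. It sets out from alpha-retinol 26, before step 16. PBr3 (Et2O, −20 °C) gives (R)-alpha-retinyl bromide F5, which is used at once with NaP(O)(OEt)2 (Michaelis–Becker reaction) to give diethyl (R)-alpha-retinylphosphonate F6. KN(SiMe3)2 in THF at −78 °C gives the potassium phosphonate carbanion F7, which is condensed with aldehyde 20 in a Horner–Wadsworth–Emmons olefination that comes back to the route at target 29.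

Step 16. The pentaenyl cation may lose the C6' proton (elimination to a retro-type hydrocarbon) or scramble chain geometry before PPh3 traps it. The fallback reverses the polarity of the union so that the ring E half is never ionised. It sets out from alpha-retinol 26 and diol 19. MnO2 oxidises 26 to (R)-alpha-retinal F8. PPh3·HBr (MeOH, 0 °C, short contact) converts the allylic alcohol of 19 into the ring A C20 phosphonium bromide F9, the non-allylic C3 hydroxyl staying free. NaOMe gives the ring A ylide F10, and Wittig condensation with F8 comes back to the route at target 29. The cost is brief exposure of the 9E enyne to an allylic cation.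

**Further compounds**

F1 | step 9 | (E)-5-[(R)-4-[(tert-butyldimethylsilyl)oxy]-2,6,6-trimethylcyclohex-1-en-1-yl]-3-methylpent-2-en-4-yn-1-ol | CC1=C(C#C/C(C)=C/CO)C(C)(C)C[C@H](O[Si](C)(C)C(C)(C)C)C1
F2 | step 9 | (E)-5-[(R)-4-[(tert-butyldimethylsilyl)oxy]-2,6,6-trimethylcyclohex-1-en-1-yl]-3-methylpent-2-en-4-ynal | CC1=C(C#C/C(C)=C/C=O)C(C)(C)C[C@H](O[Si](C)(C)C(C)(C)C)C1
F3 | step 9 | ethyl (2E,4E,6E)-9-[(R)-4-[(tert-butyldimethylsilyl)oxy]-2,6,6-trimethylcyclohex-1-en-1-yl]-3,7-dimethylnona-2,4,6-trien-8-ynoate | CC1=C(C#C/C(C)=C/C=C/C(C)=C/C(=O)OCC)C(C)(C)C[C@H](O[Si](C)(C)C(C)(C)C)C1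
F4 | step 9 | (2E,4E,6E)-9-[(R)-4-[(tert-butyldimethylsilyl)oxy]-2,6,6-trimethylcyclohex-1-en-1-yl]-3,7-dimethylnona-2,4,6-trien-8-yn-1-ol | CC1=C(C#C/C(C)=C/C=C/C(C)=C/CO)C(C)(C)C[C@H](O[Si](C)(C)C(C)(C)C)C1
F5 | step 17 | (R)-alpha-retinyl bromide | CC1=CCCC(C)(C)[C@H]1/C=C/C(C)=C/C=C/C(C)=C/CBr
F6 | step 17 | diethyl (R)-alpha-retinylphosphonate | CC1=CCCC(C)(C)[C@H]1/C=C/C(C)=C/C=C/C(C)=C/CP(=O)(OCC)OCC
F7 | step 17 | potassium carbanion of F6 | CC1=CCCC(C)(C)[C@H]1/C=C/C(C)=C/C=C/C(C)=C/[CH-]P(=O)(OCC)OCC.[K+]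
F8 | step 16 | (R)-alpha-retinal | CC1=CCCC(C)(C)[C@H]1/C=C/C(C)=C/C=C/C(C)=C/C=O
F9 | step 16 | [(2E,4E,6E)-9-[(R)-4-hydroxy-2,6,6-trimethylcyclohex-1-en-1-yl]-3,7-dimethylnona-2,4,6-trien-8-yn-1-yl]triphenylphosphonium bromide | CC1=C(C#C/C(C)=C/C=C/C(C)=C/C[P+](c2ccccc2)(c2ccccc2)c2ccccc2)C(C)(C)C[C@H](O)C1.[Br-]
F10 | step 16 | ylide of F9 | CC1=C(C#C/C(C)=C/C=C/C(C)=C/C=P(c2ccccc2)(c2ccccc2)c2ccccc2)C(C)(C)C[C@H](O)C1
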